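Assumption: the target SMILES carries no stereocentre, so the molecule is treated as achiral; squaric acid dichloride (compound 16) is taken as purchasable (otherwise one step from squaric acid with oxalyl chloride and catalytic DMF).

## Structural features

The target is a pentamer of five benzene rings A–E in a row, joined only by four diaryl ether oxygens, with thirteen free phenolic hydroxyls and no C–C bond between rings. Ring A is a 2,4,6-trihydroxyphenyl group; ring B carries O–A at C1, O–C at C6 and hydroxyls at C3 and C5; ring C carries O–B at C1, O–D at C4 and hydroxyls at C3 and C5; ring D carries O–C at C1, H at C2, hydroxyls at C3, C4 and C5 and O–E at C6; ring E is a 3,4,5-trihydroxyphenyl group. There is no stereocentre and no configurationally stable axis, so nothing stereochemical has to be set. Each ether oxygen sits on one side on a carbon flanked by two oxygen-bearing carbons (the linking carbon of A, C6 of B, C4 of C, C6 of D), so every conventional C–O coupling would involve a di-ortho-substituted, electron-rich partner. The real difficulty is ring D: five contiguous oxygens, a single C–H, two aryloxy groups on adjacent carbons (C1 and C6) and three hydroxyls that must stay distinct from the two ether oxygens. The key step exploits the fact that C3, C4, C5 and C6 of ring D with their four oxygens map atom for atom onto the C4O4 core of squaric acid, while C1 (aryloxy) and C2 (H) map onto an aryl ethynyl ether; a vinylketene/ynol ether benzannulation places the alkyne oxygen meta to the new hydroxyl with the C–H between them, which is the C1/C2/C3 pattern of ring D. The pyrogallol-type polyphenol is air-sensitive, especially under base, so the free phenols are released only in the last step under acidic, non-oxidizing conditions; the ynol ether and the cyclobutenones of the route are sensitive to acid and heat.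

## Logic of the disconnections

27 to 26. Twelve O–CH3 bonds are cut. All phenols but one are carried as methyl ethers because these survive organolithium, hydride and thermal steps and fall in one operation. The gain is an air-stable, chromatographable precursor. The demand is that the ether cleavage breaks alkyl–O bonds only, leaves the four aryl–O–aryl bonds intact, and that 27 is handled without oxygen.

26 to 15 and 21 (key disconnection). Three C–C bonds of ring D are cut: C1–C6, C2–C3 and C3–C4. C1 and C2 with the oxygen to ring C go to alkyne 15; C3–C6 with four oxygens and ring E go to cyclobutenone 21. In one sentence: ring D of 26 is made in one benzannulation from 15, which already carries rings A, B and C, and 21, which already carries ring E. The cut removes the most congested ring and, with it, the need to form either of its two aryl ether bonds at an aromatic carbon; it is also the point of full convergence. The demand is that 21 opens to a vinylketene that 15 captures with the correct polarity before it is lost otherwise, and that the second ring opening turns the vinyl group inward.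

21 to 20, 19, then 16 and 17. The O–CH3 bond at C4 of 21, the C4–H bond of 20 and the two C–O bonds at the chlorine-bearing carbons of 16 are cut. All four ring carbons and their oxygens come from 16, and the ring E ether oxygen enters as a phenol in an acyl-type substitution. The gain is three steps from two purchasable compounds. The demand is that hydride attacks the carbonyl next to the methoxy-bearing carbon of 19 and that 20 is alkylated without acid.

15 to 12, then 9 and 10. The alkyne is traced back to the two C–Cl bonds of 12, and the O–C(sp2) bond of 12 is cut. The future C1–O bond of ring D, whose ring C side is a carbon between two methoxy groups, is thus made by adding a phenoxide to a two-carbon electrophile. The demand is that the base does not metalate the methoxyarenes and that 15 is used soon after it is formed.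

9 to 7, then 5 and 6. The C4–O bond of ring C (oxygen inserted into the aryl–CHO bond of 7) and the O–C1 bond of ring C are cut. The formyl group serves twice: it activates the para C–Br bond of 6 and then becomes the phenol oxygen. The demand is that the hindered phenoxide of 5 couples with an unhindered, activated bromide.

5 to 3, then 1 and 2. The same pair of cuts is made on ring B: the C6–O bond (from the formyl group of 3) and the O–C1 bond. The ortho-formyl group of 2 activates its bromide, and both partners are purchasable. The demand is a coupling of the di-ortho-methoxy phenoxide of 1.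

## Other disconnections considered

Alternative 1: The first idea is one aryl–O bond at a time, by four copper-mediated Ullmann couplings of protected phenols with aryl halides. It would end, for example, with the union of phenol 9 and 1-bromo-3,4,5-trimethoxy-2-(3,4,5-trimethoxyphenoxy)benzene A1 to give the tridecamethyl ether A2. A1 is a pentasubstituted benzene whose five oxygens and bromine need their own regiocontrolled synthesis, since electrophilic bromination of the parent diaryl ether has two activated rings to choose from. The last coupling would pair the most hindered phenoxide with the most electron-rich, ortho-substituted bromide, where oxidative addition should be slow and reduction of the bromide should compete. The chosen plan keeps couplings only where a formyl group activates the halide, and A1 alone would need about as many steps as the whole branch to 21.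

Alternative 2: Ring D is cut at C1–C2 and C3–C4. Addition of an α-alkoxyvinyllithium reagent to squarate 19 would give 3,4-dimethoxy-4-(1-methoxyethenyl)-2-(3,4,5-trimethoxyphenoxy)cyclobut-2-en-1-one A3. Its thermal Moore-type ring expansion would give 3,4,5-trimethoxy-2-(3,4,5-trimethoxyphenoxy)phenol A4. This builds ring D with the D–O–E ether in place but leaves the C1 oxygen as a free phenol. The C–O–D bond would then still require a cross-coupling against the di-ortho-methoxy carbon of ring C, after turning A4 into an electrophile. Only one of the two ring D ethers is settled by the ring construction, the route is less convergent, and it is at least two steps longer.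

Alternative 3: The C4–O bond of ring C is cut and ring C is carried as a saturated ring. O–H insertion of A4 into the carbenoid from 2-diazocyclohexane-1,3-dione A5 (Rh2(OAc)4) would give 2-[3,4,5-trimethoxy-2-(3,4,5-trimethoxyphenoxy)phenoxy]cyclohexane-1,3-dione A6. Dehydrogenation would give the resorcinol 2-[3,4,5-trimethoxy-2-(3,4,5-trimethoxyphenoxy)phenoxy]benzene-1,3-diol A7. The hindered C–O bond forms easily at a carbon between two carbonyl groups, but the oxygen at C1 of ring C cannot be carried, because a 5-oxygenated cyclohexane-1,3-dione would lose it by β-elimination on aromatization. A7 would therefore need a later C–H oxidation and a further coupling to the hindered C6 of ring B, and ring D is not addressed at all.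

Key step: step 10

## Route

Step 1
Reactants: 1 2,4,6-trimethoxyphenol; 2 2-bromo-4,6-dimethoxybenzaldehyde
Product: 3 2,4-dimethoxy-6-(2,4,6-trimethoxyphenoxy)benzaldehyde
Conditions: CuI (10 mol %), picolinic acid (20 mol %), K3PO4, DMSO, 90 °C
Reagents that add atoms: none
Why: Ullmann-type diaryl ether synthesis; the ortho-formyl group activates the C–Br bond of 2, and the picolinic acid ligand system is one used for di-ortho-substituted phenols such as 1. No stereocentre is formed.

Step 2
Reactants: 3 2,4-dimethoxy-6-(2,4,6-trimethoxyphenoxy)benzaldehyde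
Product: 5 2,4-dimethoxy-6-(2,4,6-trimethoxyphenoxy)phenol, via aryl formate 4 (not isolated)
Conditions: mCPBA, CH2Cl2, 0 °C to rt; then K2CO3 (cat.), MeOH, rt
Reagents that add atoms: meta-chloroperoxybenzoic acid, OOC(=O)c1cccc(Cl)c1
Why: Baeyer–Villiger (Dakin-type) oxidation; the electron-rich, di-ortho-oxygenated aryl group should migrate in preference to hydrogen to give formate 4, which mild methanolysis cleaves to the phenol. The formyl group that activated the bromide thus becomes the oxygen that will link rings B and C.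

Step 3
Reactants: 5 2,4-dimethoxy-6-(2,4,6-trimethoxyphenoxy)phenol; 6 4-bromo-2,6-dimethoxybenzaldehyde
Product: 7 4-[2,4-dimethoxy-6-(2,4,6-trimethoxyphenoxy)phenoxy]-2,6-dimethoxybenzaldehyde
Conditions: CuI (10 mol %), picolinic acid (20 mol %), K3PO4, DMSO, 100 °C
Reagents that add atoms: none
Why: Ullmann-type coupling; the hindered phenoxide of 5 meets an unhindered C–Br bond activated by the para-formyl group of 6, so the steric load lies on one partner only.

Step 4
Reactants: 7 4-[2,4-dimethoxy-6-(2,4,6-trimethoxyphenoxy)phenoxy]-2,6-dimethoxybenzaldehyde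
Product: 9 4-[2,4-dimethoxy-6-(2,4,6-trimethoxyphenoxy)phenoxy]-2,6-dimethoxyphenol, via aryl formate 8 (not isolated)
Conditions: mCPBA, CH2Cl2, 0 °C to rt; then K2CO3 (cat.), MeOH, rt
Reagents that add atoms: meta-chloroperoxybenzoic acid, OOC(=O)c1cccc(Cl)c1
Why: Baeyer–Villiger (Dakin-type) oxidation as in step 2; the 2,6-dimethoxy-4-aryloxyphenyl group should migrate readily, and methanolysis of formate 8 frees the phenol that will become the oxygen between rings C and D.

Step 5
Reactants: 9 4-[2,4-dimethoxy-6-(2,4,6-trimethoxyphenoxy)phenoxy]-2,6-dimethoxyphenol; 10 trichloroethylene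
Product: 12 2-{[(E)-1,2-dichloroethenyl]oxy}-5-[2,4-dimethoxy-6-(2,4,6-trimethoxyphenoxy)phenoxy]-1,3-dimethoxybenzene, via dichloroacetylene 11 (not isolated)
Conditions: K2CO3, DMF, 70 °C
Reagents that add atoms: none
Why: Base should convert 10 into dichloroacetylene 11 in situ, and anti addition of the phenoxide of 9 and a proton across it gives the (E)-dichlorovinyl ether. This metal-free O-vinylation has the small alkyne as electrophile and should tolerate the two ortho methoxy groups.

Step 6
Reactants: 12 2-{[(E)-1,2-dichloroethenyl]oxy}-5-[2,4-dimethoxy-6-(2,4,6-trimethoxyphenoxy)phenoxy]-1,3-dimethoxybenzene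
Product: 15 5-[2,4-dimethoxy-6-(2,4,6-trimethoxyphenoxy)phenoxy]-2-(ethynyloxy)-1,3-dimethoxybenzene, via chloroalkyne 13 (not isolated), via lithium acetylide 14 (not isolated)
Conditions: n-BuLi (2.2 equiv), THF, −78 °C to −40 °C; then H2O, −78 °C; crude 15 kept cold and used at once
Reagents that add atoms: none
Why: Dehydrochlorination of 12 by n-BuLi should give chloroalkyne 13, chlorine–lithium exchange the acetylide 14, and protonation the terminal aryl ynol ether (the dichlorovinyl ether route to alkynyl ethers). 15 has no β-hydrogen for a retro-ene loss of ketene but should not be stored.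

Step 7
Reactants: 16 squaric acid dichloride (3,4-dichlorocyclobut-3-ene-1,2-dione); 17 3,4,5-trimethoxyphenol
Product: 19 3-methoxy-4-(3,4,5-trimethoxyphenoxy)cyclobut-3-ene-1,2-dione, via chloro methoxy cyclobutenedione 18 (not isolated)
Conditions: MeOH (1.0 equiv), iPr2NEt, CH2Cl2, −78 °C to 0 °C; then 17, iPr2NEt, −40 °C to 0 °C
Reagents that add atoms: methanol, CO
Why: Two successive addition–elimination reactions at the vinylogous acid chloride carbons of 16; the methoxy group introduced first slows the second substitution, so it can be done separately with the phenoxide of 17. The aryloxide cannot displace methoxide, so the mixed diester is the end point.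

Step 8
Reactants: 19 3-methoxy-4-(3,4,5-trimethoxyphenoxy)cyclobut-3-ene-1,2-dione
Product: 20 4-hydroxy-3-methoxy-2-(3,4,5-trimethoxyphenoxy)cyclobut-2-en-1-one (racemic)
Conditions: LiAlH(OtBu)3 (1.05 equiv), THF, −78 °C; then H2O
Reagents that add atoms: none
Why: 1,2-Reduction of one squarate carbonyl by a bulky hydride, as used for dialkyl squarates. The carbonyl next to the methoxy-bearing carbon should be attacked, because it is the vinylogous ester of the weaker aryloxy donor and is flanked by the smaller group. The new stereocentre at C4 forms as a racemate and disappears in step 10.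

Step 9
Reactants: 20 4-hydroxy-3-methoxy-2-(3,4,5-trimethoxyphenoxy)cyclobut-2-en-1-one
Product: 21 3,4-dimethoxy-2-(3,4,5-trimethoxyphenoxy)cyclobut-2-en-1-one (racemic)
Conditions: MeI, Ag2O, 4 Å molecular sieves, CH2Cl2, rt, dark
Reagents that add atoms: iodomethane, CI
Why: O-Methylation under neutral conditions (Ag2O/MeI), chosen because 20 loses methanol under acid and may open under strong base. The methyl ether blocks lactonization of the later ketene and becomes the C4 oxygen of ring D.

Step 10
Reactants: 15 5-[2,4-dimethoxy-6-(2,4,6-trimethoxyphenoxy)phenoxy]-2-(ethynyloxy)-1,3-dimethoxybenzene; 21 3,4-dimethoxy-2-(3,4,5-trimethoxyphenoxy)cyclobut-2-en-1-one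
Product: 26 5-{4-[2,4-dimethoxy-6-(2,4,6-trimethoxyphenoxy)phenoxy]-2,6-dimethoxyphenoxy}-2,3-dimethoxy-4-(3,4,5-trimethoxyphenoxy)phenol, via vinylketene 22 (not isolated), via vinylcyclobutenone 23 (not isolated), via dienylketene 24 (not isolated), via cyclohexadienone 25 (not isolated)
Conditions: 21 (1.5 equiv), PhMe (0.5 M in 15), 80 °C then 110 °C, argon
Reagents that add atoms: none
Why: Danheiser benzannulation, run here with a squarate-derived cyclobutenone. Heating 21 should open the four-membered ring in a conrotatory 4π electrocyclic reaction with the C4 methoxy group turning outward, which gives the (Z)-vinylketene 22. The ketene C=C of 22 should add to ynol ether 15 in a (2+2) cycloaddition in which the nucleophilic CH terminus of 15 bonds to the ketene carbonyl carbon (C2–C3 of ring D) and the oxygen-bearing alkyne carbon to the ketene α-carbon (C1–C6 of ring D), giving 23. A second 4π opening of 23, again with the oxygen substituent (the ring E aryloxy group) outward and the dimethoxyvinyl group inward, should give dienylketene 24, which closes ring D by a thermal disrotatory 6π electrocyclization (C3–C4 of ring D) to 25; enolization gives 26. No stereocentre remains in 26; those of 21, 23 and 25 are transient and racemic. The selectivity needed is regiochemical and is secured by the polarization of the ynol ether, which places the ring C aryloxy group meta to the new hydroxyl and next to the ring E aryloxy group, and by the donor-outward torquoselectivity of both ring openings, which brings the vinyl group within reach of the ketene. The closest known reactions are the benzannulation of cyclobutenones with alkoxy- and siloxyalkynes and the thermal ring expansion of 4-alkenyl-4-alkoxycyclobutenones made from squarates. An excess of 21 and a high concentration favour the one bimolecular event over unimolecular loss of 22.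

Step 11
Reactants: 26 5-{4-[2,4-dimethoxy-6-(2,4,6-trimethoxyphenoxy)phenoxy]-2,6-dimethoxyphenoxy}-2,3-dimethoxy-4-(3,4,5-trimethoxyphenoxy)phenol
Product: 27 5-{4-[2,4-dihydroxy-6-(2,4,6-trihydroxyphenoxy)phenoxy]-2,6-dihydroxyphenoxy}-4-(3,4,5-trihydroxyphenoxy)benzene-1,2,3-triol (target, CNP0243665.0)
Conditions: BBr3 (excess), CH2Cl2, −78 °C to rt; then H2O, 0 °C; work-up and reverse-phase purification under argon
Reagents that add atoms: none
Why: Lewis acid cleavage of the twelve aryl methyl ethers through aryloxyboron species; the diaryl ether C–O bonds offer no alkyl carbon to bromide and should survive. Exclusion of air protects the pyrogallol-type product from oxidation.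

## Compound list

1 | 2,4,6-trimethoxyphenol | COc1cc(OC)c(O)c(OC)c1 | starting material
2 | 2-bromo-4,6-dimethoxybenzaldehyde | COc1cc(Br)c(C=O)c(OC)c1 | starting material
3 | 2,4-dimethoxy-6-(2,4,6-trimethoxyphenoxy)benzaldehyde | COc1cc(OC)c(C=O)c(Oc2c(OC)cc(OC)cc2OC)c1 | intermediate
4 | 2,4-dimethoxy-6-(2,4,6-trimethoxyphenoxy)phenyl formate | COc1cc(OC)c(OC=O)c(Oc2c(OC)cc(OC)cc2OC)c1 | intermediate
5 | 2,4-dimethoxy-6-(2,4,6-trimethoxyphenoxy)phenol | COc1cc(OC)c(O)c(Oc2c(OC)cc(OC)cc2OC)c1 | intermediate
6 | 4-bromo-2,6-dimethoxybenzaldehyde | COc1cc(Br)cc(OC)c1C=O | starting material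
7 | 4-[2,4-dimethoxy-6-(2,4,6-trimethoxyphenoxy)phenoxy]-2,6-dimethoxybenzaldehyde | COc1cc(Oc2c(OC)cc(OC)cc2Oc2c(OC)cc(OC)cc2OC)cc(OC)c1C=O | intermediate
8 | 4-[2,4-dimethoxy-6-(2,4,6-trimethoxyphenoxy)phenoxy]-2,6-dimethoxyphenyl formate | COc1cc(Oc2c(OC)cc(OC)cc2Oc2c(OC)cc(OC)cc2OC)cc(OC)c1OC=O | intermediate
9 | 4-[2,4-dimethoxy-6-(2,4,6-trimethoxyphenoxy)phenoxy]-2,6-dimethoxyphenol | COc1cc(Oc2c(OC)cc(OC)cc2Oc2c(OC)cc(OC)cc2OC)cc(OC)c1O | intermediate
10 | trichloroethylene | ClC=C(Cl)Cl | starting material
11 | dichloroacetylene | ClC#CCl | intermediate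
12 | 2-{[(E)-1,2-dichloroethenyl]oxy}-5-[2,4-dimethoxy-6-(2,4,6-trimethoxyphenoxy)phenoxy]-1,3-dimethoxybenzene | COc1cc(Oc2c(OC)cc(OC)cc2Oc2c(OC)cc(OC)cc2OC)cc(OC)c1O/C(Cl)=C\Cl | intermediate
13 | 2-[(chloroethynyl)oxy]-5-[2,4-dimethoxy-6-(2,4,6-trimethoxyphenoxy)phenoxy]-1,3-dimethoxybenzene | COc1cc(Oc2c(OC)cc(OC)cc2Oc2c(OC)cc(OC)cc2OC)cc(OC)c1OC#CCl | intermediate
14 | lithium {4-[2,4-dimethoxy-6-(2,4,6-trimethoxyphenoxy)phenoxy]-2,6-dimethoxyphenoxy}ethynide | COc1cc(Oc2c(OC)cc(OC)cc2Oc2c(OC)cc(OC)cc2OC)cc(OC)c1OC#C[Li] | intermediate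
15 | 5-[2,4-dimethoxy-6-(2,4,6-trimethoxyphenoxy)phenoxy]-2-(ethynyloxy)-1,3-dimethoxybenzene | COc1cc(Oc2c(OC)cc(OC)cc2Oc2c(OC)cc(OC)cc2OC)cc(OC)c1OC#C | intermediate
16 | squaric acid dichloride (3,4-dichlorocyclobut-3-ene-1,2-dione) | O=C1C(Cl)=C(Cl)C1=O | starting material
17 | 3,4,5-trimethoxyphenol | COc1cc(O)cc(OC)c1OC | starting material
18 | 3-chloro-4-methoxycyclobut-3-ene-1,2-dione | COC1=C(Cl)C(=O)C1=O | intermediate
19 | 3-methoxy-4-(3,4,5-trimethoxyphenoxy)cyclobut-3-ene-1,2-dione | COC1=C(Oc2cc(OC)c(OC)c(OC)c2)C(=O)C1=O | intermediate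
20 | 4-hydroxy-3-methoxy-2-(3,4,5-trimethoxyphenoxy)cyclobut-2-en-1-one (racemic) | COC1=C(Oc2cc(OC)c(OC)c(OC)c2)C(=O)C1O | intermediate
21 | 3,4-dimethoxy-2-(3,4,5-trimethoxyphenoxy)cyclobut-2-en-1-one (racemic) | COC1C(OC)=C(Oc2cc(OC)c(OC)c(OC)c2)C1=O | intermediate
22 | (3Z)-3,4-dimethoxy-2-(3,4,5-trimethoxyphenoxy)buta-1,3-dien-1-one | O=C=C(Oc1cc(OC)c(OC)c(OC)c1)/C(OC)=C/OC | intermediate
23 | 4-[(Z)-1,2-dimethoxyethenyl]-3-{4-[2,4-dimethoxy-6-(2,4,6-trimethoxyphenoxy)phenoxy]-2,6-dimethoxyphenoxy}-4-(3,4,5-trimethoxyphenoxy)cyclobut-2-en-1-one (racemic) | O=C1C=C(Oc2c(OC)cc(Oc3c(OC)cc(OC)cc3Oc3c(OC)cc(OC)cc3OC)cc2OC)C1(Oc1cc(OC)c(OC)c(OC)c1)/C(OC)=C/OC | intermediate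
24 | (3Z,5Z)-3-{4-[2,4-dimethoxy-6-(2,4,6-trimethoxyphenoxy)phenoxy]-2,6-dimethoxyphenoxy}-5,6-dimethoxy-4-(3,4,5-trimethoxyphenoxy)hexa-1,3,5-trien-1-one | O=C=C/C(Oc1c(OC)cc(Oc2c(OC)cc(OC)cc2Oc2c(OC)cc(OC)cc2OC)cc1OC)=C(/Oc1cc(OC)c(OC)c(OC)c1)\C(OC)=C\OC | intermediate
25 | 3-{4-[2,4-dimethoxy-6-(2,4,6-trimethoxyphenoxy)phenoxy]-2,6-dimethoxyphenoxy}-5,6-dimethoxy-4-(3,4,5-trimethoxyphenoxy)cyclohexa-2,4-dien-1-one (racemic) | O=C1C=C(Oc2c(OC)cc(Oc3c(OC)cc(OC)cc3Oc3c(OC)cc(OC)cc3OC)cc2OC)C(Oc2cc(OC)c(OC)c(OC)c2)=C(OC)C1OC | intermediate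
26 | 5-{4-[2,4-dimethoxy-6-(2,4,6-trimethoxyphenoxy)phenoxy]-2,6-dimethoxyphenoxy}-2,3-dimethoxy-4-(3,4,5-trimethoxyphenoxy)phenol | COc1cc(OC)c(Oc2cc(OC)cc(OC)c2Oc2cc(OC)c(Oc3cc(O)c(OC)c(OC)c3Oc3cc(OC)c(OC)c(OC)c3)c(OC)c2)c(OC)c1 | intermediate
27 | 5-{4-[2,4-dihydroxy-6-(2,4,6-trihydroxyphenoxy)phenoxy]-2,6-dihydroxyphenoxy}-4-(3,4,5-trihydroxyphenoxy)benzene-1,2,3-triol | Oc1cc(O)c(Oc2cc(O)cc(O)c2Oc2cc(O)c(Oc3cc(O)c(O)c(O)c3Oc3cc(O)c(O)c(O)c3)c(O)c2)c(O)c1 | target

## Step count and risk

Total step count: 11. Longest linear sequence: 8 steps (steps 1, 2, 3, 4, 5, 6, 10, 11); the branch to 21 has 3 steps (7, 8, 9).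

Step 10 (key step). The one bimolecular event, capture of vinylketene 22 by 15, may lose to unimolecular or self-reactions: acylation of the electron-rich ring E by the ketene, oligomerization of the ketene, or polymerization of the terminal ynol ether at the temperature needed for ring opening. The fallback sets out from 19 and 9 and comes back to the route at 27. Addition of 1-ethoxyvinyllithium (ethyl vinyl ether, t-BuLi, THF, −78 °C) to 19 at the carbonyl that the hydride of step 8 attacks, with trapping of the alkoxide by MeOTf, should give 4-(1-ethoxyethenyl)-3,4-dimethoxy-2-(3,4,5-trimethoxyphenoxy)cyclobut-2-en-1-one F1. Heating in toluene at 110 °C (Moore-type ring expansion: 4π opening, 6π closure, enolization) should give 5-ethoxy-3,4-dimethoxy-2-(3,4,5-trimethoxyphenoxy)phenol F2, which is ring D with the D–O–E ether in place. Tf2O and pyridine should give 5-ethoxy-3,4-dimethoxy-2-(3,4,5-trimethoxyphenoxy)phenyl trifluoromethanesulfonate F3. Coupling of F3 with phenol 9 (Pd2(dba)3, a di-tert-butyl biaryl phosphine, K3PO4, toluene, 100 °C) should give 5-{4-[2,4-dimethoxy-6-(2,4,6-trimethoxyphenoxy)phenoxy]-2,6-dimethoxyphenoxy}-1-ethoxy-2,3-dimethoxy-4-(3,4,5-trimethoxyphenoxy)benzene F4, which BBr3 as in step 11 should convert into 27.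

Step 8. The two carbonyl groups of 19 differ only through a methoxy versus an aryloxy donor, so hydride may add with poor regioselectivity, or may displace the aryloxide by conjugate addition. The fallback sets out from 16 and 17 and comes back at 21. 16 with two equivalents of 17 (iPr2NEt, CH2Cl2) should give the symmetric 3,4-bis(3,4,5-trimethoxyphenoxy)cyclobut-3-ene-1,2-dione F5, in which the hydride has no choice. LiAlH(OtBu)3 should give 4-hydroxy-2,3-bis(3,4,5-trimethoxyphenoxy)cyclobut-2-en-1-one F6, and Ag2O/MeI should give 4-methoxy-2,3-bis(3,4,5-trimethoxyphenoxy)cyclobut-2-en-1-one F7. Catalytic NaOMe in MeOH at 0 °C should then exchange only the aryloxy group at C3, the vinylogous ester position, by conjugate addition–elimination to give 21.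

Step 6. The terminal aryl ynol ether may hydrate or polymerize during isolation, and n-BuLi may metalate a methoxy-flanked ring position. The fallback sets out from 14 and comes back at 26. Quenching 14 with Me3SiCl instead of water should give the storable 5-[2,4-dimethoxy-6-(2,4,6-trimethoxyphenoxy)phenoxy]-1,3-dimethoxy-2-{[(trimethylsilyl)ethynyl]oxy}benzene F8. Benzannulation of F8 with 21 under the conditions of step 10 should give 3-{4-[2,4-dimethoxy-6-(2,4,6-trimethoxyphenoxy)phenoxy]-2,6-dimethoxyphenoxy}-5,6-dimethoxy-4-(3,4,5-trimethoxyphenoxy)-2-(trimethylsilyl)phenol F9, and protodesilylation (TFA, CH2Cl2, 0 °C) should give 26.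

Step 3. The di-ortho-substituted phenoxide of 5 may couple slowly, so that reduction of the bromide and decomposition of the aldehyde take over. The fallback sets out from 6 and 5 and comes back at 7. Miyaura-type borylation of 6 with B2(OH)4 (Pd(OAc)2, XPhos, KOAc, EtOH, 80 °C) should give (4-formyl-3,5-dimethoxyphenyl)boronic acid F10. Chan–Lam coupling of F10 with 5 (Cu(OAc)2, pyridine, 4 Å molecular sieves, air, CH2Cl2, rt), a reaction type used for di-ortho-substituted phenols, should give 7.

Step 11. Cleavage of twelve ethers may stop short, a diaryl ether may be cut by the strong Lewis acid, and the free polyphenol may oxidize during isolation. The fallback sets out from 26 and comes back at 27. After the BBr3 treatment the crude product is acetylated in the same flask (Ac2O, pyridine) to 5-{4-[2,4-diacetoxy-6-(2,4,6-triacetoxyphenoxy)phenoxy]-2,6-diacetoxyphenoxy}-4-(3,4,5-triacetoxyphenoxy)benzene-1,2,3-triyl triacetate F11. F11 can be purified on silica in air and separated from partly methylated material, and HCl in degassed MeOH then releases 27 under acidic, oxygen-free conditions.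

## Further compounds

F1 | step 10 | 4-(1-ethoxyethenyl)-3,4-dimethoxy-2-(3,4,5-trimethoxyphenoxy)cyclobut-2-en-1-one (racemic) | CCOC(=C)C1(OC)C(OC)=C(Oc2cc(OC)c(OC)c(OC)c2)C1=O
F2 | step 10 | 5-ethoxy-3,4-dimethoxy-2-(3,4,5-trimethoxyphenoxy)phenol | CCOc1cc(O)c(Oc2cc(OC)c(OC)c(OC)c2)c(OC)c1OC
F3 | step 10 | 5-ethoxy-3,4-dimethoxy-2-(3,4,5-trimethoxyphenoxy)phenyl trifluoromethanesulfonate | CCOc1cc(OS(=O)(=O)C(F)(F)F)c(Oc2cc(OC)c(OC)c(OC)c2)c(OC)c1OC
F4 | step 10 | 5-{4-[2,4-dimethoxy-6-(2,4,6-trimethoxyphenoxy)phenoxy]-2,6-dimethoxyphenoxy}-1-ethoxy-2,3-dimethoxy-4-(3,4,5-trimethoxyphenoxy)benzene | CCOc1cc(Oc2c(OC)cc(Oc3c(OC)cc(OC)cc3Oc3c(OC)cc(OC)cc3OC)cc2OC)c(Oc2cc(OC)c(OC)c(OC)c2)c(OC)c1OC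
F5 | step 8 | 3,4-bis(3,4,5-trimethoxyphenoxy)cyclobut-3-ene-1,2-dione | O=C1C(Oc2cc(OC)c(OC)c(OC)c2)=C(Oc2cc(OC)c(OC)c(OC)c2)C1=O
F6 | step 8 | 4-hydroxy-2,3-bis(3,4,5-trimethoxyphenoxy)cyclobut-2-en-1-one (racemic) | O=C1C(Oc2cc(OC)c(OC)c(OC)c2)=C(Oc2cc(OC)c(OC)c(OC)c2)C1O
F7 | step 8 | 4-methoxy-2,3-bis(3,4,5-trimethoxyphenoxy)cyclobut-2-en-1-one (racemic) | COC1C(Oc2cc(OC)c(OC)c(OC)c2)=C(Oc2cc(OC)c(OC)c(OC)c2)C1=O
F8 | step 6 | 5-[2,4-dimethoxy-6-(2,4,6-trimethoxyphenoxy)phenoxy]-1,3-dimethoxy-2-{[(trimethylsilyl)ethynyl]oxy}benzene | COc1cc(Oc2c(OC)cc(OC)cc2Oc2c(OC)cc(OC)cc2OC)cc(OC)c1OC#C[Si](C)(C)C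
F9 | step 6 | 3-{4-[2,4-dimethoxy-6-(2,4,6-trimethoxyphenoxy)phenoxy]-2,6-dimethoxyphenoxy}-5,6-dimethoxy-4-(3,4,5-trimethoxyphenoxy)-2-(trimethylsilyl)phenol | COc1cc(OC)c(Oc2cc(OC)cc(OC)c2Oc2cc(OC)c(Oc3c([Si](C)(C)C)c(O)c(OC)c(OC)c3Oc3cc(OC)c(OC)c(OC)c3)c(OC)c2)c(OC)c1
F10 | step 3 | (4-formyl-3,5-dimethoxyphenyl)boronic acid | COc1cc(B(O)O)cc(OC)c1C=O
F11 | step 11 | 5-{4-[2,4-diacetoxy-6-(2,4,6-triacetoxyphenoxy)phenoxy]-2,6-diacetoxyphenoxy}-4-(3,4,5-triacetoxyphenoxy)benzene-1,2,3-triyl triacetate | CC(=O)Oc1cc(OC(C)=O)c(Oc2cc(OC(C)=O)cc(OC(C)=O)c2Oc2cc(OC(C)=O)c(Oc3cc(OC(C)=O)c(OC(C)=O)c(OC(C)=O)c3Oc3cc(OC(C)=O)c(OC(C)=O)c(OC(C)=O)c3)c(OC(C)=O)c2)c(OC(C)=O)c1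
A1 | alternative 1 | 1-bromo-3,4,5-trimethoxy-2-(3,4,5-trimethoxyphenoxy)benzene | COc1cc(Br)c(Oc2cc(OC)c(OC)c(OC)c2)c(OC)c1OC
A2 | alternative 1 | tridecamethyl ether of the target | COc1cc(OC)c(Oc2cc(OC)cc(OC)c2Oc2cc(OC)c(Oc3cc(OC)c(OC)c(OC)c3Oc3cc(OC)c(OC)c(OC)c3)c(OC)c2)c(OC)c1
A3 | alternative 2 | 3,4-dimethoxy-4-(1-methoxyethenyl)-2-(3,4,5-trimethoxyphenoxy)cyclobut-2-en-1-one (racemic) | COC(=C)C1(OC)C(OC)=C(Oc2cc(OC)c(OC)c(OC)c2)C1=O
A4 | alternative 2 | 3,4,5-trimethoxy-2-(3,4,5-trimethoxyphenoxy)phenol | COc1cc(O)c(Oc2cc(OC)c(OC)c(OC)c2)c(OC)c1OC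
A5 | alternative 3 | 2-diazocyclohexane-1,3-dione | [N-]=[N+]=C1C(=O)CCCC1=O
A6 | alternative 3 | 2-[3,4,5-trimethoxy-2-(3,4,5-trimethoxyphenoxy)phenoxy]cyclohexane-1,3-dione | COc1cc(OC2C(=O)CCCC2=O)c(Oc2cc(OC)c(OC)c(OC)c2)c(OC)c1OC
A7 | alternative 3 | 2-[3,4,5-trimethoxy-2-(3,4,5-trimethoxyphenoxy)phenoxy]benzene-1,3-diol | COc1cc(Oc2c(O)cccc2O)c(Oc2cc(OC)c(OC)c(OC)c2)c(OC)c1OC
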